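The route rests on disconnecting the C6–CH3 bond in the cyclopentanone ring of the cyclopenta[c]pyridine core. On that ring the C6 methyl and the C5 hydroxyl share one face, and C6 adjoins the C7 carbonyl, so it can act as an enolate carbon. The C5 oxygen therefore carries the future methyl carbon as an O–SiMe2–CH2I arm. On enolisation C6 attacks that carbon. In one operation this forms the C6–CH2 bond, closes a temporary cis-fused 1,2-oxasilolane and sets the quaternary C6 centre from C5 alone. The precursor is the fully assembled dienyl-substituted 5-silyloxy-6-methoxy-7-oxo ester, which lacks only the methyl group. Fluoride finally excises silicon, leaving CH3 and OH.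

Key step: step 12

Assumption: C6 of 9, 10, 17, 19 and 20 carries an enolisable hydrogen, so these compounds are expected as mixtures of C6 epimers. Each is drawn as the epimer with the methoxy group trans to the C5 oxygen (6S in the 5R series). Both epimers give the same enolate 21.

Step 1
Reactants: 1 2,5-dibromopyridine; 2 dimethyl oxalate
Product: 4 methyl 2-(2,5-dibromopyridin-4-yl)-2-oxoacetate, via 2,5-dibromo-4-lithiopyridine 3 (not isolated)
Conditions: LiN(i-Pr)2 (1.05 equiv), THF, −78 °C, 30 min; cannulated into 2 (3 equiv), THF, −78 °C; aqueous quench at −78 °C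
Reagents that add atoms: none
Why: Directed ortho-lithiation next to the C5 bromine takes place at C4 at low temperature before halogen migration or pyridyne formation, and acylation of the aryllithium by excess oxalate under inverse addition stops at the α-keto ester because the tetrahedral adduct survives until the quench.

Step 2
Reactants: 4 methyl 2-(2,5-dibromopyridin-4-yl)-2-oxoacetate; 5 methyl methoxyacetate
Product: 7 dimethyl 2-(2,5-dibromopyridin-4-yl)-2-hydroxy-3-methoxybutanedioate (racemic; both diastereomers), via lithium enolate of methyl methoxyacetate 6 (not isolated)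
Conditions: 5 (1.15 equiv), LiN(i-Pr)2 (1.1 equiv), THF, −78 °C; then 4, −78 °C; aqueous quench at −78 °C
Reagents that add atoms: none
Why: Aldol addition of an ester enolate to the very electrophilic, non-enolisable ketone of the aryl keto ester forms the C5–C6 bond, and the two new stereocentres need no control here because C5 is resolved in step 4 and C6 is erased in step 12.

Step 3
Reactants: 7 dimethyl 2-(2,5-dibromopyridin-4-yl)-2-hydroxy-3-methoxybutanedioate
Product: 9 methyl rac-3-bromo-5-hydroxy-6-methoxy-7-oxo-6,7-dihydro-5H-cyclopenta[c]pyridine-5-carboxylate, via doubly magnesiated diester 8 (not isolated)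
Conditions: i-PrMgCl·LiCl (2.2 equiv), THF, −40 °C to −10 °C; aq NH4Cl
Reagents that add atoms: none
Why: Parham-type cyclisation, in which the hydroxyl is deprotonated first, bromine–magnesium exchange then occurs at the pyridine C5 bromine (the position that exchanges in 2,5-dibromopyridines, here helped by the neighbouring alkoxide), and the arylmagnesium can acylate only at the methoxy-bearing ester through a five-membered transition state, the ketone being shielded as its enolate until work-up.

Step 4
Reactants: 9 methyl rac-3-bromo-5-hydroxy-6-methoxy-7-oxo-6,7-dihydro-5H-cyclopenta[c]pyridine-5-carboxylate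
Product: 10 methyl (5R,6S)-3-bromo-5-hydroxy-6-methoxy-7-oxo-6,7-dihydro-5H-cyclopenta[c]pyridine-5-carboxylate
Conditions: preparative supercritical-fluid chromatography, amylose tris(3,5-dimethylphenylcarbamate) phase, CO2/MeOH, 35 °C
Reagents that add atoms: none
Why: Resolution of enantiomers on a chiral stationary phase, placed after the last strongly basic operation on the free aldol, secures the 5R configuration (to be confirmed by anomalous-dispersion X-ray analysis at bromine), and both C6 epimers of the 5R series are pooled.

Step 5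
Reactants: 11 (S)-2-methylbutan-1-ol
Product: 12 (S)-2-methylbutanal
Conditions: TEMPO (1 mol %), KBr (10 mol %), NaOCl (1.1 equiv), NaHCO3 buffer, CH2Cl2/H2O, 0 °C
Reagents that add atoms: none
Why: Anelli oxidation stops at the aldehyde, and the buffered two-phase medium at 0 °C is established to leave the α-stereocentre of this aldehyde intact.

Step 6
Reactants: 12 (S)-2-methylbutanal; 13 2-(triphenylphosphoranylidene)propanal
Product: 14 (2E,4S)-2,4-dimethylhex-2-enal
Conditions: 13 (1.2 equiv), toluene, 80 °C, sealed flask
Reagents that add atoms: none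
Why: Wittig olefination with a stabilised formyl ylide should give the E-trisubstituted enal, the ylide being too weakly basic to epimerise the aldehyde and the hindered product enal reacting on only slowly.

Step 7
Reactants: 14 (2E,4S)-2,4-dimethylhex-2-enal
Product: 15 (3E,5S)-3,5-dimethylhept-3-en-1-yne
Conditions: Me3SiCHN2 (1.2 equiv), n-BuLi (1.2 equiv), THF, −78 °C; then 14, −78 °C to 0 °C
Reagents that add atoms: (trimethylsilyl)diazomethane, C[Si](C)(C)C=[N+]=[N-]
Why: Colvin rearrangement (Peterson-type olefination to a diazoalkene, loss of nitrogen and a 1,2-hydrogen shift) converts the enal into the terminal enyne and avoids the carbonate/methanol media that add methanol to enals.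

Step 8
Reactants: 15 (3E,5S)-3,5-dimethylhept-3-en-1-yne
Product: 16 tributyl[(1E,3E,5S)-3,5-dimethylhepta-1,3-dien-1-yl]stannane
Conditions: Bu3SnH (1.15 equiv), PdCl2(PPh3)2 (2 mol %), THF, 0 °C
Reagents that add atoms: tributyltin hydride, CCCC[SnH](CCCC)CCCC
Why: Palladium-catalysed hydrostannation adds H and Sn syn across the terminal alkyne and places tin at the unhindered terminus because of the branching at C3, which sets the 1E alkene.

Step 9
Reactants: 10 methyl (5R,6S)-3-bromo-5-hydroxy-6-methoxy-7-oxo-6,7-dihydro-5H-cyclopenta[c]pyridine-5-carboxylate; 16 tributyl[(1E,3E,5S)-3,5-dimethylhepta-1,3-dien-1-yl]stannane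
Product: 17 methyl (5R,6S)-3-[(1E,3E,5S)-3,5-dimethylhepta-1,3-dien-1-yl]-5-hydroxy-6-methoxy-7-oxo-6,7-dihydro-5H-cyclopenta[c]pyridine-5-carboxylate
Conditions: Pd2(dba)3 (2.5 mol %), AsPh3 (20 mol %), NMP, 50 °C, dark
Reagents that add atoms: none
Why: Stille coupling, in which the bromine next to the ring nitrogen and para to the acyl group adds readily to zerovalent palladium, the dienyl group is transferred with retention of both alkene geometries, and the base-free medium spares the β-hydroxy ketone from retro-aldol cleavage and dehydration so that C5 is not scrambled.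

Step 10
Reactants: 17 methyl (5R,6S)-3-[(1E,3E,5S)-3,5-dimethylhepta-1,3-dien-1-yl]-5-hydroxy-6-methoxy-7-oxo-6,7-dihydro-5H-cyclopenta[c]pyridine-5-carboxylate; 18 (bromomethyl)chlorodimethylsilane
Product: 19 methyl (5R,6S)-5-{[(bromomethyl)dimethylsilyl]oxy}-3-[(1E,3E,5S)-3,5-dimethylhepta-1,3-dien-1-yl]-6-methoxy-7-oxo-6,7-dihydro-5H-cyclopenta[c]pyridine-5-carboxylate
Conditions: 18 (1.5 equiv), imidazole (3 equiv), CH2Cl2, 0 °C to rt; filtration through deactivated silica
Reagents that add atoms: none
Why: Silyl ether formation with a chlorosilane as small as Me3SiCl, activated by imidazole, should reach even the tertiary carbinol, and the weak base at low temperature leaves the C5 centre untouched.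

Step 11
Reactants: 19 methyl (5R,6S)-5-{[(bromomethyl)dimethylsilyl]oxy}-3-[(1E,3E,5S)-3,5-dimethylhepta-1,3-dien-1-yl]-6-methoxy-7-oxo-6,7-dihydro-5H-cyclopenta[c]pyridine-5-carboxylate
Product: 20 methyl (5R,6S)-3-[(1E,3E,5S)-3,5-dimethylhepta-1,3-dien-1-yl]-5-{[(iodomethyl)dimethylsilyl]oxy}-6-methoxy-7-oxo-6,7-dihydro-5H-cyclopenta[c]pyridine-5-carboxylate
Conditions: NaI (5 equiv), dry acetone, rt, dark; filtered, concentrated and used at once
Reagents that add atoms: sodium iodide, [Na+].[I-]
Why: Finkelstein exchange, fast at an α-silyl carbon and driven by precipitation of NaBr, installs the better leaving group so that substitution can outrun β-elimination in the next step.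

Step 12
Reactants: 20 methyl (5R,6S)-3-[(1E,3E,5S)-3,5-dimethylhepta-1,3-dien-1-yl]-5-{[(iodomethyl)dimethylsilyl]oxy}-6-methoxy-7-oxo-6,7-dihydro-5H-cyclopenta[c]pyridine-5-carboxylate
Product: 22 cis-fused siloxane (5R,6S; C5–O–SiMe2–CH2–C6 bridge on the skeleton of 23), via potassium enolate 21 (not isolated)
Conditions: KN(SiMe3)2 (1.05 equiv, toluene solution), THF (0.01 M), −78 °C to −40 °C; pH 7 phosphate buffer
Reagents that add atoms: none
Why: Proposed new method: KN(SiMe3)2 removes the only acidic hydrogen of 20 (C6–H, between the C7 carbonyl and the methoxy oxygen) from either epimer to give the planar enolate 21, and its C6 carbon displaces iodide from the Si–CH2–I carbon held on the C5 oxygen in an intramolecular SN2 reaction that forms the C6–CH2 bond. The closest known reaction types are intramolecular enolate alkylation, intermolecular enolate alkylation by (iodomethyl)trialkylsilanes (α-silyl halides being fast SN2 partners) and the radical cyclisation of (bromomethyl)dimethylsilyl ethers, but an anionic closure of such a tether onto an enolate carbon is not established. The 1,2-oxasilolane ring (C5, O, Si, CH2, C6) closes in a 5-(enolexo)-exo-tet mode, which is allowed for enolates, and the long Si–O and Si–C bonds ease the collinear C6···CH2···I alignment. The new C6 stereocentre is controlled by the C5 stereocentre through the tether, because the three-atom O–Si–CH2 arm reaches only the enolate face that carries the C5 oxygen and a trans-fused bicyclo[3.3.0] array is out of reach, so CH2 ends cis to O and OMe cis to CO2Me. The step needs C- over O-alkylation (O-attack would require a seven-membered ring from an oxygen that points away from the arm), substitution over β-elimination of the silanolate (favoured by iodide as leaving group, −78 °C and a reactive potassium enolate) and ring closure over dimerisation (0.01 M). The silyl ether also keeps the C5 oxygen from triggering retro-aldol cleavage, and one equivalent of base leaves the allylic C–H bonds of the side chain and its stereocentre untouched.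

Step 13
Reactants: 22 cis-fused siloxane (5R,6S; C5–O–SiMe2–CH2–C6 bridge on the skeleton of 23)
Product: 23 methyl (5R,6S)-3-[(1E,3E,5S)-3,5-dimethylhepta-1,3-dien-1-yl]-5-hydroxy-6-methoxy-6-methyl-7-oxo-6,7-dihydro-5H-cyclopenta[c]pyridine-5-carboxylate
Conditions: Bu4NF·3H2O (5 equiv), DMF, 0 °C to 40 °C
Reagents that add atoms: none
Why: Fluoride-promoted, hydroxyl-assisted protodesilylation of a 1,2-oxasilolane, known from the products of silicon-tethered radical cyclisations, cleaves the Si–O bond and, through pentacoordinate silicon, protonates the Si–CH2 bond with water, without touching a bond at C5 or C6, while the water keeps the C5 hydroxyl protonated and so holds back retro-aldol cleavage.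

Compound list
1 | 2,5-dibromopyridine | Brc1ccc(Br)nc1 | starting material
2 | dimethyl oxalate | COC(=O)C(=O)OC | starting material
3 | 2,5-dibromo-4-lithiopyridine | [Li]c1cc(Br)ncc1Br | intermediate
4 | methyl 2-(2,5-dibromopyridin-4-yl)-2-oxoacetate | COC(=O)C(=O)c1cc(Br)ncc1Br | intermediate
5 | methyl methoxyacetate | COCC(=O)OC | starting material
6 | lithium enolate of methyl methoxyacetate | COC=C(OC)O[Li] | intermediate
7 | dimethyl 2-(2,5-dibromopyridin-4-yl)-2-hydroxy-3-methoxybutanedioate (racemic; both diastereomers) | COC(=O)C(OC)C(O)(C(=O)OC)c1cc(Br)ncc1Br | intermediate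
8 | doubly magnesiated diester (chloromagnesium alkoxide at the carbinol, MgCl in place of the pyridine C5 bromine) | COC(=O)C(OC)C(O[Mg]Cl)(C(=O)OC)c1cc(Br)ncc1[Mg]Cl | intermediate
9 | methyl rac-3-bromo-5-hydroxy-6-methoxy-7-oxo-6,7-dihydro-5H-cyclopenta[c]pyridine-5-carboxylate | COC1C(=O)c2cnc(Br)cc2C1(O)C(=O)OC | intermediate
10 | methyl (5R,6S)-3-bromo-5-hydroxy-6-methoxy-7-oxo-6,7-dihydro-5H-cyclopenta[c]pyridine-5-carboxylate | Brc1cc2c(cn1)C(=O)[C@@H](OC)[C@@]2(O)C(=O)OC | intermediate
11 | (S)-2-methylbutan-1-ol | CC[C@H](C)CO | starting material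
12 | (S)-2-methylbutanal | CC[C@H](C)C=O | intermediate
13 | 2-(triphenylphosphoranylidene)propanal | CC(C=O)=P(c1ccccc1)(c1ccccc1)c1ccccc1 | starting material
14 | (2E,4S)-2,4-dimethylhex-2-enal | CC[C@H](C)/C=C(C)/C=O | intermediate
15 | (3E,5S)-3,5-dimethylhept-3-en-1-yne | CC[C@H](C)/C=C(C)/C#C | intermediate
16 | tributyl[(1E,3E,5S)-3,5-dimethylhepta-1,3-dien-1-yl]stannane | CC[C@H](C)/C=C(C)/C=C/[Sn](CCCC)(CCCC)CCCC | intermediate
17 | methyl (5R,6S)-3-[(1E,3E,5S)-3,5-dimethylhepta-1,3-dien-1-yl]-5-hydroxy-6-methoxy-7-oxo-6,7-dihydro-5H-cyclopenta[c]pyridine-5-carboxylate | CC[C@H](C)/C=C(C)/C=C/c1cc2c(cn1)C(=O)[C@@H](OC)[C@@]2(O)C(=O)OC | intermediate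
18 | (bromomethyl)chlorodimethylsilane | C[Si](C)(Cl)CBr | starting material
19 | methyl (5R,6S)-5-{[(bromomethyl)dimethylsilyl]oxy}-3-[(1E,3E,5S)-3,5-dimethylhepta-1,3-dien-1-yl]-6-methoxy-7-oxo-6,7-dihydro-5H-cyclopenta[c]pyridine-5-carboxylate | CC[C@H](C)/C=C(C)/C=C/c1cc2c(cn1)C(=O)[C@@H](OC)[C@@]2(O[Si](C)(C)CBr)C(=O)OC | intermediate
20 | methyl (5R,6S)-3-[(1E,3E,5S)-3,5-dimethylhepta-1,3-dien-1-yl]-5-{[(iodomethyl)dimethylsilyl]oxy}-6-methoxy-7-oxo-6,7-dihydro-5H-cyclopenta[c]pyridine-5-carboxylate | CC[C@H](C)/C=C(C)/C=C/c1cc2c(cn1)C(=O)[C@@H](OC)[C@@]2(O[Si](C)(C)CI)C(=O)OC | intermediate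
21 | potassium C6=C7 enolate of 20 | CC[C@H](C)/C=C(C)/C=C/c1cc2c(cn1)C([O-])=C(OC)[C@@]2(O[Si](C)(C)CI)C(=O)OC.[K+] | intermediate
22 | methyl (5R,6S)-3-[(1E,3E,5S)-3,5-dimethylhepta-1,3-dien-1-yl]-6-methoxy-7-oxo-5,6-[oxy(dimethylsilanediyl)methylene]-6,7-dihydro-5H-cyclopenta[c]pyridine-5-carboxylate (O on C5, CH2 on C6; cis-fused 1,2-oxasilolane) | CC[C@H](C)/C=C(C)/C=C/c1cc2c(cn1)C(=O)[C@]3(OC)C[Si](C)(C)O[C@]23C(=O)OC | intermediate
23 | methyl (5R,6S)-3-[(1E,3E,5S)-3,5-dimethylhepta-1,3-dien-1-yl]-5-hydroxy-6-methoxy-6-methyl-7-oxo-6,7-dihydro-5H-cyclopenta[c]pyridine-5-carboxylate | CC[C@H](C)/C=C(C)/C=C/c1cc2c(cn1)C(=O)[C@@](C)(OC)[C@@]2(O)C(=O)OC | target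

Total step count: 13.
Longest linear sequence: 9 steps. This is steps 1–4 and 9–13 from 1; the branch from 11 through steps 5–8 and 9–13 is equally long.

Steps most likely to fail

**Step 12 (the labelled step).**
- Risk: β-elimination of the silanolate from enolate 21 may outrun ring closure, or the base may attack silicon and strip the tether.
- The fallback keeps the tether but replaces the anion by a radical. This is known chemistry: the silicon-tethered radical cyclisation of (bromomethyl)dimethylsilyl ethers of allylic alcohols.
- It sets out from bromide 19. Me3SiOTf and Et3N in CH2Cl2 at 0 °C should give, without a free enolate, the trimethylsilyl enol ether F1.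
- Slow addition of Bu3SnH and AIBN in benzene at 80 °C should generate the α-silyl radical. This closes 5-exo-trig onto C6 on the face of the C5 oxygen and leaves a C7 radical stabilised by oxygen and the pyridine ring. Hydrogen transfer then gives the 7-silyloxy siloxane F2, whose C7 configuration is inconsequential.
- Bu4NF in wet DMF can now be heated because no ketone is present. It should remove all silicon and give the 5,7-diol F3.
- MnO2 in CH2Cl2 or Dess–Martin periodinane oxidises only the secondary pyridylic alcohol, and the route is rejoined at target 23.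

**Step 13.**
- Risk: under basic fluoride the liberated C5 carbinol may undergo reversible retro-aldol cleavage of the C5–C6 bond, which would scramble both ring stereocentres. The C–Si cleavage may also need heating that the aldol and the methyl ester do not tolerate.
- The fallback takes the carbonyl group away for the duration of the desilylation.
- It sets out from 22. Luche reduction (NaBH4, CeCl3·7H2O, MeOH, −40 °C) should give the 7-hydroxy siloxane F4, in which no retro-aldol path exists.
- Bu4NF in wet DMF at 70 °C should then give the same 5,7-diol F3 as above.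
- Dess–Martin periodinane restores the C7 ketone, so the route is rejoined at 23.

**Step 3.**
- Risk: addition of the Grignard reagent to the unhindered α-methoxy ester, or retro-aldol fragmentation of the magnesium alkoxide, may compete with bromine–magnesium exchange at the hindered bromine.
- The fallback closes the ring at the C5–C6 bond instead of the C7–C7a bond.
- It sets out from keto ester 4. NaBH4 in MeOH at −20 °C should give the racemic hydroxy ester F5, and t-BuMe2SiCl with imidazole its silyl ether F6.
- i-PrMgCl·LiCl at −40 °C, followed by N-methoxy-N-methyl-2-methoxyacetamide, should give the methoxyacetyl ketone F7.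
- HF·pyridine should release the free hydroxy ester F8, and Dess–Martin periodinane should give the keto ester F9.
- F9 should close with catalytic Et3N in an intramolecular 5-(enolexo)-exo-trig aldol addition, and the route is rejoined at 9.

Further compounds
F1 | step 12 | trimethylsilyl enol ether (C6=C7) of bromide 19 | CC[C@H](C)/C=C(C)/C=C/c1cc2c(cn1)C(O[Si](C)(C)C)=C(OC)[C@@]2(O[Si](C)(C)CBr)C(=O)OC
F2 | step 12 | 7-(trimethylsilyloxy) analogue of siloxane 22 (C7 drawn with O cis to the siloxane ring) | CC[C@H](C)/C=C(C)/C=C/c1cc2c(cn1)[C@H](O[Si](C)(C)C)[C@]3(OC)C[Si](C)(C)O[C@]23C(=O)OC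
F3 | step 12 | 5,7-diol (7-hydroxy analogue of target 23) | CC[C@H](C)/C=C(C)/C=C/c1cc2c(cn1)[C@H](O)[C@@](C)(OC)[C@@]2(O)C(=O)OC
F4 | step 13 | 7-hydroxy analogue of siloxane 22 | CC[C@H](C)/C=C(C)/C=C/c1cc2c(cn1)[C@H](O)[C@]3(OC)C[Si](C)(C)O[C@]23C(=O)OC
F5 | step 3 | methyl rac-2-(2,5-dibromopyridin-4-yl)-2-hydroxyacetate | COC(=O)C(O)c1cc(Br)ncc1Br
F6 | step 3 | methyl rac-2-(tert-butyldimethylsilyloxy)-2-(2,5-dibromopyridin-4-yl)acetate | COC(=O)C(O[Si](C)(C)C(C)(C)C)c1cc(Br)ncc1Br
F7 | step 3 | methyl rac-2-[2-bromo-5-(methoxyacetyl)pyridin-4-yl]-2-(tert-butyldimethylsilyloxy)acetate | COCC(=O)c1cnc(Br)cc1C(O[Si](C)(C)C(C)(C)C)C(=O)OC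
F8 | step 3 | methyl rac-2-[2-bromo-5-(methoxyacetyl)pyridin-4-yl]-2-hydroxyacetate | COCC(=O)c1cnc(Br)cc1C(O)C(=O)OC
F9 | step 3 | methyl 2-[2-bromo-5-(methoxyacetyl)pyridin-4-yl]-2-oxoacetate | COCC(=O)c1cnc(Br)cc1C(=O)C(=O)OC
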